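You cannot tell side product from zero in the summer run: its largest reading is 1.1% at 50.0 s, against a scatter of 1 percentage point. So give the side step a ceiling before you charge anything.

| flask | starting complex | incoming ligand | temperature | remark | time |
|---|---|---|---|---|---|
| summer | 0.030 M | 0.050 M | 50 °C | run made earlier |  |
| maple | 0.020 M | 0.0500 M | 50 °C |  | 4.0 min |
| elm | 0.020 M | 0.0500 M | 75 °C |  | 4.0 min |

summer run (percent of the starting complex charged)

| time / s | starting complex / % | complex with two exchanged / % | complex with three exchanged / % | side product / % | complex with one exchanged / % |
|---|---|---|---|---|---|
| 12.0 | 90.0 | 4.4 | 0 | 0 | 7.3 |
| 25.0 | 81.6 | 6.3 | 0.9 | 0 | 13.3 |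
| 40.0 | 73.2 | 9.8 | 0.8 | 0.5 | 16.2 |
| 50.0 | 68.6 | 15.8 | 0.5 | 1.1 | 14.3 |
| 60.0 | 62.7 | 19.5 | 1.3 | 0.8 | 14.2 |
| 80.0 | 56.1 | 24.5 | 0 | 0 | 15.2 |

(readings scatter by 1 percentage point)

1. which of these there is most of at the end, counted by the starting complex in it, maple (complex with one exchanged / complex with three exchanged / complex with two exchanged / side product / starting complex)
2. which of these there is most of at the end, counted by the starting complex in it, elm (complex with one exchanged / complex with three exchanged / complex with two exchanged / side product / starting complex)
3. final amount of the leader among these, as a percentage of the starting complex charged, in maple
4. final amount of the leader among these, as a percentage of the starting complex charged, in elm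

- candidate steps: starting complex + incoming ligand -> leaving ligand + complex with one exchanged; complex with one exchanged + incoming ligand -> leaving ligand + complex with two exchanged; complex with two exchanged + incoming ligand -> leaving ligand + complex with three exchanged; complex with two exchanged -> side product
- the earlier runs do not show what temperature does; that part of a forecast is a guess

Call k_L the first-order rate constant by which complex with two exchanged passes into side product. Compare rates at one moment: side product grows at k_L times the amount of that complex. The complex climbed roughly in a straight line, so treat its time integral up to 50.0 s as a triangle, 3.95 s. Divide the largest side-product reading by this area to get the leak ceiling 0.00278 s⁻¹, a value read from scattered readings. As a half-life it is 4.15 min, about as long as the 4.0 min planned for maple.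

Now ask how the comparison drifts. While the complex climbs, side product over complex with two exchanged grows as k_L t divided by 2, with t the time in the flask. The kept share, a selectivity, is therefore one over one plus that ratio. At the ceiling, maple keeps 75.0%.

The forecast says complex with two exchanged leads maple at 60% and complex with two exchanged leads elm at 58%, holding that three-exchanged and “side product stay within noise”. Treat its maple figure as what has passed on to that complex, and my own reckoning keeps 45.0%, which is lower than the forecast. The temperature effect is a guess, so give the leak a 6-fold speed-up in elm, the low end of the forecast's guess, which I apply to this step myself. Elm then keeps 33.3%, a third of what passes, so I expect more side product than complex with two exchanged. Charge maple as written, and run elm as a test of the leak, not as a way to make that complex.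

Maple gives complex with two exchanged first at 48.0%; elm gives side product first at 90.1%.

    starting complex + incoming ligand → leaving ligand + complex with one exchanged (k = 0.180 L mol⁻¹ s⁻¹, Ea = 53.0 kJ mol⁻¹)
    complex with one exchanged + incoming ligand → leaving ligand + complex with two exchanged (k = 0.760 L mol⁻¹ s⁻¹, Ea = 36.0 kJ mol⁻¹)
    complex with two exchanged + incoming ligand → leaving ligand + complex with three exchanged (k = 0.00830 L mol⁻¹ s⁻¹, Ea = 60.0 kJ mol⁻¹)
    complex with two exchanged → side product (k = 0.00220 s⁻¹, Ea = 102 kJ mol⁻¹)
    (constants at 50 °C)

In maple, the half-life of complex with two exchanged by the leak alone is 5.3 min, shorter than the 28 min by the step to complex with three exchanged alone. Put the ceiling to use on elm: from 2.00 min to 4.00 min, side product gains 19 points while complex with two exchanged falls from 9.87% to 1.99%. Take the logarithmic mean of those two amounts, since the complex falls along a curve, and that gain in elm asks for a leak about 11.6 times 0.00278 s⁻¹.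

Readings and results come from a simulation from invented constants; scatter was added.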